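The flavone is cut at the bond between C2 of the pyranone ring and C1' of the 2-hydroxy-4,5-dimethoxyphenyl ring. The key step is a one-pot C–H zincation/Negishi arylation. It exploits the C2–H of the 4H-chromen-4-one, the sp2 C–H flanked by ring oxygen O1 and vinylogous to the C4 carbonyl. The fully oxygenated A/C bicycle (5,7-bis(benzyloxy)-8-methoxychromone) therefore needs no handle at C2 and is joined directly to the B-ring bromide 1-(benzyloxy)-2-bromo-4,5-dimethoxybenzene. The chromone arises from a commercial dibenzyl phloroacetophenone by ortho-iodination, copper-catalysed methoxylation and enaminone cyclisation. One hydrogenolysis then frees the three phenols.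

Key step: step 5

Remark: the target has no stereocentre, so no stereocontrol is needed; compounds 1 and 6 are taken as catalogue chemicals.

Step 1
Reactants: 1 1-[2,4-bis(benzyloxy)-6-hydroxyphenyl]ethan-1-one
Product: 2 1-[4,6-bis(benzyloxy)-2-hydroxy-3-iodophenyl]ethan-1-one
Conditions: NIS (1.05 equiv), TFA (10 mol%), MeCN, 0 °C → rt
Reagents that add atoms: N-iodosuccinimide, O=C1CCC(=O)N1I
Why: Electrophilic aromatic iodination, expected at the ring carbon ortho to the free, hydrogen-bonded phenol OH (the usual halogenation site of 2-hydroxy-4,6-dialkoxyacetophenones), with one equivalent of NIS to limit di-iodination.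

Step 2
Reactants: 2 1-[4,6-bis(benzyloxy)-2-hydroxy-3-iodophenyl]ethan-1-one
Product: 3 1-[4,6-bis(benzyloxy)-2-hydroxy-3-methoxyphenyl]ethan-1-one
Conditions: CuI (10 mol%), 3,4,7,8-tetramethyl-1,10-phenanthroline (20 mol%), Cs2CO3 (2.5 equiv), MeOH/toluene, 110 °C (sealed); aq. NH4Cl work-up
Reagents that add atoms: methanol, CO
Why: Copper-catalysed Ullmann-type C–O coupling of an aryl iodide with methanol, in which the neighbouring phenoxide should assist copper while the benzyl ethers and the ketone tolerate carbonate base.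

Step 3
Reactants: 3 1-[4,6-bis(benzyloxy)-2-hydroxy-3-methoxyphenyl]ethan-1-one
Product: 5 5,7-bis(benzyloxy)-8-methoxy-4H-chromen-4-one, via enaminone 4 (not isolated)
Conditions: DMF-DMA (3 equiv), toluene, 95 °C; evaporate; conc. HCl, CH2Cl2, rt → 40 °C
Reagents that add atoms: N,N-dimethylformamide dimethyl acetal, COC(OC)N(C)C
Why: Enaminone formation at the acetyl methyl group followed by acid-promoted 6-endo addition of the only free phenol and loss of dimethylamine (standard chromone synthesis), which fixes the methoxy group at C8 because the cyclising hydroxyl is the one next to it.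

Step 4
Reactants: 6 2-bromo-4,5-dimethoxyphenol
Product: 7 1-(benzyloxy)-2-bromo-4,5-dimethoxybenzene
Conditions: BnBr (1.1 equiv), K2CO3 (1.5 equiv), DMF, rt
Reagents that add atoms: benzyl bromide, BrCc1ccccc1
Why: Williamson ether synthesis on a phenoxide, which masks the acidic OH from the organozinc of the next step with a group that leaves in the final hydrogenolysis.

Step 5
Reactants: 5 5,7-bis(benzyloxy)-8-methoxy-4H-chromen-4-one; 7 1-(benzyloxy)-2-bromo-4,5-dimethoxybenzene
Product: 9 5,7-bis(benzyloxy)-2-[2-(benzyloxy)-4,5-dimethoxyphenyl]-8-methoxy-4H-chromen-4-one, via bis(chromon-2-yl)zinc 8 (not isolated)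
Conditions: TMP2Zn·2MgCl2·2LiCl (0.6 equiv), THF, −30 °C, 1 h; then 7 (0.9 equiv), Pd(OAc)2 (2 mol%), SPhos (4 mol%), −30 → 50 °C; aq. NH4Cl
Reagents that add atoms: none
Why: The zinc amide, with its MgCl2 bound to the C4 carbonyl, should remove the C2–H of the pyranone ring (the most acidic sp2 C–H, α to O1 and vinylogous to the activated carbonyl) to give the C2-zinc species 8; Pd(0)/SPhos then inserts into the C–Br bond of 7, the chromonyl group is transferred from zinc and reductive elimination forms the C2–C1' bond. The closest known reaction type is the regioselective C2-zincation of chromones with TMP-zinc amide bases followed by Negishi cross-coupling, an established entry to flavones. No ring is closed and no stereocentre is formed. The step needs metalation at C2 rather than C3, C6 or the benzylic positions, which the higher acidity of C2–H and the low kinetic basicity of the zinc amide at −30 °C should secure; the non-nucleophilic TMP amide also avoids conjugate opening of the pyranone. The bulky biarylphosphine is chosen to accommodate the ortho-benzyloxy group of the electron-rich bromide.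

Step 6
Reactants: 9 5,7-bis(benzyloxy)-2-[2-(benzyloxy)-4,5-dimethoxyphenyl]-8-methoxy-4H-chromen-4-one
Product: 10 5,7-dihydroxy-2-(2-hydroxy-4,5-dimethoxyphenyl)-8-methoxy-4H-chromen-4-one
Conditions: H2 (1 atm), 10% Pd/C, THF/MeOH, rt
Reagents that add atoms: none
Why: Catalytic hydrogenolysis of the three benzyl aryl ethers, under which the methyl ethers and the conjugated C2=C3 bond of the flavone are expected to survive.

Compound list
1 | 1-[2,4-bis(benzyloxy)-6-hydroxyphenyl]ethan-1-one | CC(=O)c1c(O)cc(OCc2ccccc2)cc1OCc1ccccc1 | starting material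
2 | 1-[4,6-bis(benzyloxy)-2-hydroxy-3-iodophenyl]ethan-1-one | CC(=O)c1c(O)c(I)c(OCc2ccccc2)cc1OCc1ccccc1 | intermediate
3 | 1-[4,6-bis(benzyloxy)-2-hydroxy-3-methoxyphenyl]ethan-1-one | CC(=O)c1c(O)c(OC)c(OCc2ccccc2)cc1OCc1ccccc1 | intermediate
4 | (E)-1-[4,6-bis(benzyloxy)-2-hydroxy-3-methoxyphenyl]-3-(dimethylamino)prop-2-en-1-one | CN(C)/C=C/C(=O)c1c(O)c(OC)c(OCc2ccccc2)cc1OCc1ccccc1 | intermediate
5 | 5,7-bis(benzyloxy)-8-methoxy-4H-chromen-4-one | COc1c(OCc2ccccc2)cc(OCc2ccccc2)c2c(=O)ccoc12 | intermediate
6 | 2-bromo-4,5-dimethoxyphenol | COc1cc(O)c(Br)cc1OC | starting material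
7 | 1-(benzyloxy)-2-bromo-4,5-dimethoxybenzene | COc1cc(OCc2ccccc2)c(Br)cc1OC | intermediate
8 | bis[5,7-bis(benzyloxy)-8-methoxy-4-oxo-4H-chromen-2-yl]zinc | COc1c(OCc2ccccc2)cc(OCc2ccccc2)c2c(=O)cc([Zn]c3cc(=O)c4c(OCc5ccccc5)cc(OCc5ccccc5)c(OC)c4o3)oc12 | intermediate
9 | 5,7-bis(benzyloxy)-2-[2-(benzyloxy)-4,5-dimethoxyphenyl]-8-methoxy-4H-chromen-4-one | COc1cc(OCc2ccccc2)c(-c2cc(=O)c3c(OCc4ccccc4)cc(OCc4ccccc4)c(OC)c3o2)cc1OC | intermediate
10 | 5,7-dihydroxy-2-(2-hydroxy-4,5-dimethoxyphenyl)-8-methoxy-4H-chromen-4-one | COc1cc(O)c(-c2cc(=O)c3c(O)cc(O)c(OC)c3o2)cc1OC | target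

Total step count: 6. Longest linear sequence: 5 steps (1 → 2 → 3 → 5 → 9 → 10).

Steps most likely to fail

Step 5. Zincation may go partly to C3 or stay incomplete, and oxidative addition into the electron-rich, ortho-substituted bromide may be slow enough for the zinc species to be protonated or homocoupled. The fallback replaces C–H metalation by conjugate arylation and sets out from 7 and 5. Bromide 7 is converted by bromine–lithium exchange (n-BuLi, THF, −78 °C), B(OiPr)3 and aqueous acid into [2-(benzyloxy)-4,5-dimethoxyphenyl]boronic acid F1. Palladium(II)-catalysed conjugate addition of this acid to chromone 5 (Pd(OCOCF3)2, 2,2'-bipyridine, aqueous 1,2-dichloroethane, 60 °C) should give racemic 5,7-bis(benzyloxy)-2-[2-(benzyloxy)-4,5-dimethoxyphenyl]-8-methoxychroman-4-one F2. Dehydrogenation (I2 cat., DMSO, 120 °C) re-forms the C2=C3 bond and the route is rejoined at 9.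

Step 2. Reductive loss of iodine or a sluggish coupling at the doubly ortho-flanked carbon may dominate. The fallback introduces the oxygen through a formyl group instead of a halide and sets out from 1, so it also bypasses step 1 should the iodination lack site control. Magnesium-mediated ortho-formylation (MgCl2, Et3N, paraformaldehyde, MeCN, reflux) should give 3-acetyl-4,6-bis(benzyloxy)-2-hydroxybenzaldehyde F3. Dakin oxidation (H2O2, aq. NaOH) converts the aldehyde into 1-[4,6-bis(benzyloxy)-2,3-dihydroxyphenyl]ethan-1-one F4. Methylation of the non-chelated 3-hydroxyl (MeI 1.0 equiv, K2CO3, acetone) returns to the route at 3.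

Step 6. The C2=C3 bond may be over-reduced, or cleavage of the peri 5-benzyl ether may stall on the catalyst. The fallback sets out from 9 and removes the benzyl groups by Lewis-acid cleavage instead of hydrogenation: BCl3 with pentamethylbenzene as cation scavenger in CH2Cl2 at −78 °C, conditions under which aryl methyl ethers are expected to persist, leading directly to 10.

Further compounds
F1 | step 5 | [2-(benzyloxy)-4,5-dimethoxyphenyl]boronic acid | COc1cc(OCc2ccccc2)c(B(O)O)cc1OC
F2 | step 5 | rac-5,7-bis(benzyloxy)-2-[2-(benzyloxy)-4,5-dimethoxyphenyl]-8-methoxychroman-4-one | COc1cc(OCc2ccccc2)c(C2CC(=O)c3c(OCc4ccccc4)cc(OCc4ccccc4)c(OC)c3O2)cc1OC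
F3 | step 2 | 3-acetyl-4,6-bis(benzyloxy)-2-hydroxybenzaldehyde | CC(=O)c1c(O)c(C=O)c(OCc2ccccc2)cc1OCc1ccccc1
F4 | step 2 | 1-[4,6-bis(benzyloxy)-2,3-dihydroxyphenyl]ethan-1-one | CC(=O)c1c(O)c(O)c(OCc2ccccc2)cc1OCc1ccccc1
F0 | step 6 | none | none
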